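**Plan**

1. Retrosynthesis: the C6 ester is cut first, then the C6–H bond (hydride), then the ring bond C7–C8 of the seven-membered ring, read as the aldol retron C6(=O)–C7H2–C8(OH)CH3. Next come C4–isopropyl, C2=C3 (metathesis), C3–C4 (vinyl addition) and C1–C5 ([3,3]).
2. Forward: an acyclic allylic ester undergoes Ireland–Claisen rearrangement (C1–C5), ring-closing metathesis gives the cyclopentenone, and isopropyl is added at C4. The C5 vinyl group then becomes a bromomethyl ketone, the C8 ketone on the C1 arm is unmasked, and the seven-membered ring is closed last.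
3. Enabling feature: in the seven-membered ring (C5, C6, C7, C8, C9, C10, C1) the oxygens on C6 and C8 are 1,3-related with the CH2 group C7 between them, and the ring is trans-fused to the cyclopentene through C1 and C5. A regiospecific C7 enolate of a C6 ketone can therefore add to a C8 methyl ketone.
4. Stereochemistry: (R)-but-3-yn-2-ol is the only chiral source. C1 and C5 come from chirality transfer in the chair Claisen, C4 from attack anti to the C5 vinyl and C1 methyl groups, C8 from the chelated aldol ring closure, and C6 from reduction directed by the C8 hydroxyl.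
5. Helpers, all removed later: dioxolane on the C8 ketone, TES on the C4 hydroxyl (which also stops it from directing the reduction), the ketone oxidation level at C6, bromine at C7, and TBS on the phenol.

Key step: step 14

Remark: the locants C1–C10 are those of the daucane skeleton of the target and are used for the corresponding carbons of every intermediate. C1 is the quaternary ring-fusion carbon with CH3, C2=C3 the ring alkene, C4 the isopropyl carbinol, C5 the ring-fusion CH, C6 the ester carbinol, C7 a CH2, C8 the methyl carbinol, and C9 and C10 are CH2 groups.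

Step 1
Reactants: 1 (R)-but-3-yn-2-ol; 2 2-(2-bromoethyl)-2-methyl-1,3-dioxolane
Product: 3 (2R)-6-(2-methyl-1,3-dioxolan-2-yl)hex-3-yn-2-ol
Conditions: 1, n-BuLi (2.1 equiv), THF, −78 → 0 °C; then 2, DMPU, 0 °C → rt
Reagents that add atoms: none
Why: Acetylide alkylation: the acetylide carbon of the O,C-dianion displaces the primary bromide (SN2), the alkoxide being the poorer nucleophile, and the carbinol stereocentre from the chiral pool is not involved.

Step 2
Reactants: 3 (2R)-6-(2-methyl-1,3-dioxolan-2-yl)hex-3-yn-2-ol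
Product: 5 (2R,3Z)-4-iodo-6-(2-methyl-1,3-dioxolan-2-yl)hex-3-en-2-ol, via alkenylalanate 4 (not isolated)
Conditions: Red-Al, THF, 0 °C → rt; EtOAc; then I2, THF, −78 → 0 °C
Reagents that add atoms: iodine, II
Why: Hydroxyl-directed trans-hydroalumination of the propargylic alcohol puts hydride on the proximal and aluminium on the distal alkyne carbon within a five-membered alanate, and iodinolysis of the C–Al bond with retention leaves iodine cis to the carbinol carbon (Z).

Step 3
Reactants: 5 (2R,3Z)-4-iodo-6-(2-methyl-1,3-dioxolan-2-yl)hex-3-en-2-ol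
Product: 6 (2R,3E)-4-methyl-6-(2-methyl-1,3-dioxolan-2-yl)hex-3-en-2-ol
Conditions: MeZnCl (3 equiv), Pd(PPh3)4 (5 mol%), THF, rt
Reagents that add atoms: methylzinc chloride, C[Zn]Cl
Why: Negishi cross-coupling of the alkenyl iodide proceeds with retention of alkene geometry, so the new methyl group is cis and the ketal-bearing chain trans to the carbinol carbon (E).

Step 4
Reactants: 6 (2R,3E)-4-methyl-6-(2-methyl-1,3-dioxolan-2-yl)hex-3-en-2-ol; 7 but-3-enoic acid
Product: 8 (2R,3E)-4-methyl-6-(2-methyl-1,3-dioxolan-2-yl)hex-3-en-2-yl but-3-enoate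
Conditions: DCC, DMAP (5 mol%), CH2Cl2, 0 °C
Reagents that add atoms: none
Why: Steglich esterification acylates the O–H bond, so the carbinol configuration is retained, and the low temperature and low DMAP loading limit conjugation of the but-3-enoate to the crotonate.

Step 5
Reactants: 8 (2R,3E)-4-methyl-6-(2-methyl-1,3-dioxolan-2-yl)hex-3-en-2-yl but-3-enoate
Product: 11 (2R,3S,4E)-2-ethenyl-3-methyl-3-[2-(2-methyl-1,3-dioxolan-2-yl)ethyl]hex-4-enoic acid, via silyl ketene acetal 9 (not isolated), via trimethylsilyl ester 10 (not isolated)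
Conditions: LDA, THF–DMPU (3:1), −78 °C; TMSCl, −78 °C → rt, then 45 °C; aq. citric acid
Reagents that add atoms: none
Why: Ireland–Claisen rearrangement: enolisation in the presence of DMPU should give the Z(O)-dienolate (vinyl cis to OSi), and the chair transition state with the carbinol methyl, the C1 chain (E-alkene) and the vinyl group all equatorial transfers the carbinol chirality to C1 (quaternary) and C5 at once, placing the C5 vinyl group and the C1 chain on opposite faces of the future cyclopentene (the trans ring fusion).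

Step 6
Reactants: 11 (2R,3S,4E)-2-ethenyl-3-methyl-3-[2-(2-methyl-1,3-dioxolan-2-yl)ethyl]hex-4-enoic acid
Product: 13 (2R,3S,4E)-2-ethenyl-N-methoxy-N,3-dimethyl-3-[2-(2-methyl-1,3-dioxolan-2-yl)ethyl]hex-4-enamide, via acyl imidazolide 12 (not isolated)
Conditions: CDI, CH2Cl2, 0 °C → rt; then MeNH(OMe)·HCl, rt
Reagents that add atoms: N,O-dimethylhydroxylamine hydrochloride, CNOC.Cl
Why: Weinreb amide formation through the acyl imidazolide runs under nearly neutral conditions, so the acidic, allylic C5–H is neither epimerised nor moved into conjugation.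

Step 7
Reactants: 13 (2R,3S,4E)-2-ethenyl-N-methoxy-N,3-dimethyl-3-[2-(2-methyl-1,3-dioxolan-2-yl)ethyl]hex-4-enamide
Product: 14 (4R,5S,6E)-4-ethenyl-5-methyl-5-[2-(2-methyl-1,3-dioxolan-2-yl)ethyl]octa-1,6-dien-3-one
Conditions: CH2=CHMgBr, THF, −20 → 0 °C; inverse quench into cold aq. KHSO4
Reagents that add atoms: vinylmagnesium bromide, C=C[Mg]Br
Why: Weinreb ketone synthesis: the chelated tetrahedral adduct prevents over-addition, and the cold acidic quench removes the liberated amine before it can add to the new enone.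

Step 8
Reactants: 14 (4R,5S,6E)-4-ethenyl-5-methyl-5-[2-(2-methyl-1,3-dioxolan-2-yl)ethyl]octa-1,6-dien-3-one
Product: 15 (4S,5R)-5-ethenyl-4-methyl-4-[2-(2-methyl-1,3-dioxolan-2-yl)ethyl]cyclopent-2-en-1-one
Conditions: Grubbs second-generation catalyst (5 mol%), 1,4-benzoquinone (10 mol%), CH2Cl2, 40 °C
Reagents that add atoms: none
Why: Ring-closing metathesis between the enone vinyl group and the propenyl group on C1 closes the five-membered ring (C2=C3) with loss of propene, while the C5 vinyl group could only form a four-membered ring and is kept.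

Step 9
Reactants: 15 (4S,5R)-5-ethenyl-4-methyl-4-[2-(2-methyl-1,3-dioxolan-2-yl)ethyl]cyclopent-2-en-1-one
Product: 16 (1S,4S,5R)-5-ethenyl-4-methyl-4-[2-(2-methyl-1,3-dioxolan-2-yl)ethyl]-1-(propan-2-yl)cyclopent-2-en-1-ol
Conditions: i-PrMgCl, anhydrous CeCl3, THF, −78 °C
Reagents that add atoms: isopropylmagnesium chloride, CC(C)[Mg]Cl
Why: Organocerium 1,2-addition suppresses enolisation of the acidic C5–H and β-hydride reduction, and attack on the C4 carbonyl anti to the adjacent C5 vinyl group and the C1 methyl group (both on the same face) sets C4 with isopropyl cis to H5 and the hydroxyl cis to the vinyl group.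

Step 10
Reactants: 16 (1S,4S,5R)-5-ethenyl-4-methyl-4-[2-(2-methyl-1,3-dioxolan-2-yl)ethyl]-1-(propan-2-yl)cyclopent-2-en-1-ol
Product: 17 triethyl{[(1S,4S,5R)-5-ethenyl-4-methyl-4-[2-(2-methyl-1,3-dioxolan-2-yl)ethyl]-1-(propan-2-yl)cyclopent-2-en-1-yl]oxy}silane
Conditions: TESOTf, 2,6-lutidine, CH2Cl2, −78 → −40 °C
Reagents that add atoms: triethylsilyl trifluoromethanesulfonate, CC[Si](CC)(CC)OS(=O)(=O)C(F)(F)F
Why: Silylation of the tertiary allylic alcohol with the silyl triflate under buffered conditions; the ether prevents retro-aldol cleavage, quenching of the later enolate and competing direction of the C6 reduction by the C4 oxygen.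

Step 11
Reactants: 17 triethyl{[(1S,4S,5R)-5-ethenyl-4-methyl-4-[2-(2-methyl-1,3-dioxolan-2-yl)ethyl]-1-(propan-2-yl)cyclopent-2-en-1-yl]oxy}silane
Product: 18 1-[(1R,2S,5S)-5-methyl-5-[2-(2-methyl-1,3-dioxolan-2-yl)ethyl]-2-(propan-2-yl)-2-(triethylsilyloxy)cyclopent-3-en-1-yl]ethan-1-one
Conditions: PdCl2 (10 mol%), Cu(OAc)2·H2O (20 mol%), O2 (1 atm), DMA–H2O (7:1), rt
Reagents that add atoms: water, O
Why: Tsuji–Wacker oxidation converts only the monosubstituted alkene into the methyl ketone (Markovnikov; C6 carbonyl, C7 methyl), the hindered 1,2-disubstituted ring alkene being inert, and the copper acetate variant is acid-free so that ketal and silyl ether survive.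

Step 12
Reactants: 18 1-[(1R,2S,5S)-5-methyl-5-[2-(2-methyl-1,3-dioxolan-2-yl)ethyl]-2-(propan-2-yl)-2-(triethylsilyloxy)cyclopent-3-en-1-yl]ethan-1-one
Product: 20 2-bromo-1-[(1R,2S,5S)-5-methyl-5-[2-(2-methyl-1,3-dioxolan-2-yl)ethyl]-2-(propan-2-yl)-2-(triethylsilyloxy)cyclopent-3-en-1-yl]ethan-1-one, via trimethylsilyl enol ether 19 (not isolated)
Conditions: LiHMDS, TMSCl, THF, −78 °C; then NBS, THF, −78 → 0 °C
Reagents that add atoms: N-bromosuccinimide, O=C1CCC(=O)N1Br
Why: Kinetic deprotonation occurs at the methyl group C7 (C5–H lies between two fully substituted carbons), and bromination of the resulting silyl enol ether fixes the halogen regiospecifically at C7 while the other ketone is still a ketal.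

Step 13
Reactants: 20 2-bromo-1-[(1R,2S,5S)-5-methyl-5-[2-(2-methyl-1,3-dioxolan-2-yl)ethyl]-2-(propan-2-yl)-2-(triethylsilyloxy)cyclopent-3-en-1-yl]ethan-1-one
Product: 21 2-bromo-1-[(1R,2S,5S)-5-methyl-5-(3-oxobutyl)-2-(propan-2-yl)-2-(triethylsilyloxy)cyclopent-3-en-1-yl]ethan-1-one
Conditions: PPTS (cat.), acetone–H2O (10:1), 40 °C
Reagents that add atoms: water, O
Why: Mild acid-catalysed ketal hydrolysis frees the C8 methyl ketone, and the tertiary triethylsilyl ether and the α-bromo ketone should tolerate pyridinium tosylate.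

Step 14
Reactants: 21 2-bromo-1-[(1R,2S,5S)-5-methyl-5-(3-oxobutyl)-2-(propan-2-yl)-2-(triethylsilyloxy)cyclopent-3-en-1-yl]ethan-1-one
Product: 23 (1S,4S,5R,8R)-8-hydroxy-4-(triethylsilyloxy)dauc-2-en-6-one, via samarium enolate 22 (not isolated)
Conditions: SmI2 (2.5 equiv), THF, −78 °C, slow addition of 21 (final 0.005 M); sat. aq. NH4Cl at −78 °C
Reagents that add atoms: none
Why: Two single-electron transfers from SmI2 cleave the C7–Br bond and give the samarium(III) enolate regiospecifically at C7 without any proton transfer, and this enolate adds to the C8 ketone; the closest known reaction type is the samarium Reformatsky/aldol cyclisation of α-halo ketones onto carbonyl groups, which is used for medium-ring ketols. The seven-membered ring closes in the 7-(enolendo)-exo-trig mode through a chair-like transition state that is trans-fused to the cyclopentene, because the C6 arm on C5 and the C10 arm on C1 are already trans. The new stereocentre C8 is controlled by the Sm(III) bridge between the enolate oxygen on C6 and the ketone oxygen: the C8 oxygen takes the pseudo-axial site syn to the C6 oxygen, which lies on the face of the angular C1 methyl, and the C8 methyl takes the pseudo-equatorial site pointing away from the ring, giving 8-OH cis to the C1 methyl. The step needs chemoselective reduction of the α-bromo ketone beside two ketones (secured by −78 °C and the absence of HMPA), ring closure faster than enolate equilibration to C5 or C9 (secured by the low temperature, the non-basic medium and high dilution) and the C8 face (secured by the chelate and the trans fusion). The competing five-membered aldol from C9 onto C6 would need a trans-fused bicyclo[3.3.0]octane and is not expected.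

Step 15
Reactants: 23 (1S,4S,5R,8R)-8-hydroxy-4-(triethylsilyloxy)dauc-2-en-6-one
Product: 24 (1S,4S,5S,6S,8R)-4-(triethylsilyloxy)dauc-2-ene-6,8-diol
Conditions: Me4NBH(OAc)3, MeCN–AcOH (1:1), −30 °C
Reagents that add atoms: none
Why: Evans–Saksena reduction: the tertiary C8 hydroxyl exchanges onto boron and delivers hydride intramolecularly to C6 from its own face, so the new C6 hydroxyl is trans to the C8 hydroxyl (1,3-anti), equatorial and cis to H5, and the silylated C4 oxygen cannot compete as a directing group.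

Step 16
Reactants: 25 4-hydroxy-3-methoxybenzoic acid (vanillic acid)
Product: 27 4-(tert-butyldimethylsilyloxy)-3-methoxybenzoic acid, via bis-silyl derivative 26 (not isolated)
Conditions: TBSCl (2.5 equiv), imidazole, DMF, rt; then AcOH–THF–H2O (3:1:1), rt
Reagents that add atoms: tert-butyldimethylsilyl chloride, CC(C)(C)[Si](C)(C)Cl
Why: Silylation of phenol and acid followed by selective hydrolysis of the much more labile silyl ester leaves the aryl silyl ether in place.

Step 17
Reactants: 24 (1S,4S,5S,6S,8R)-4-(triethylsilyloxy)dauc-2-ene-6,8-diol; 27 4-(tert-butyldimethylsilyloxy)-3-methoxybenzoic acid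
Product: 28 (1S,4S,5S,6S,8R)-8-hydroxy-4-(triethylsilyloxy)dauc-2-en-6-yl 4-(tert-butyldimethylsilyloxy)-3-methoxybenzoate
Conditions: 27 (3 equiv), DCC, DMAP (1 equiv), CH2Cl2, rt
Reagents that add atoms: none
Why: Steglich esterification acylates the secondary, equatorial C6 hydroxyl and leaves the tertiary C8 hydroxyl untouched; the C6 configuration is retained because the acyl–oxygen bond is the one formed.

Step 18
Reactants: 28 (1S,4S,5S,6S,8R)-8-hydroxy-4-(triethylsilyloxy)dauc-2-en-6-yl 4-(tert-butyldimethylsilyloxy)-3-methoxybenzoate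
Product: 29 (1S,4S,5S,6S,8R)-4,8-dihydroxydauc-2-en-6-yl 4-hydroxy-3-methoxybenzoate (CNP0113302.1)
Conditions: TBAF (3 equiv), AcOH (3 equiv), THF, 0 °C → rt
Reagents that add atoms: none
Why: Fluoride-mediated desilylation cleaves the aryl silyl ether and the tertiary triethylsilyl ether in one operation, and the acetic acid buffer protects the ester and the tertiary allylic alcohol from base- or acid-induced side reactions.

**Compound list**

1 | (R)-but-3-yn-2-ol | C[C@@H](O)C#C | starting material
2 | 2-(2-bromoethyl)-2-methyl-1,3-dioxolane | CC1(CCBr)OCCO1 | starting material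
3 | (2R)-6-(2-methyl-1,3-dioxolan-2-yl)hex-3-yn-2-ol | C[C@@H](O)C#CCCC1(C)OCCO1 | intermediate
4 | sodium alkenylalanate, not isolated: five-membered O–Al–C=CH–CH(CH3) ring, Al carrying two 2-methoxyethoxy groups and the chain-bearing alkene carbon | C[C@H]1O[Al-](OCCOC)(OCCOC)C(CCC2(C)OCCO2)=C1.[Na+] | intermediate
5 | (2R,3Z)-4-iodo-6-(2-methyl-1,3-dioxolan-2-yl)hex-3-en-2-ol | C[C@@H](O)/C=C(\I)CCC1(C)OCCO1 | intermediate
6 | (2R,3E)-4-methyl-6-(2-methyl-1,3-dioxolan-2-yl)hex-3-en-2-ol | C[C@@H](O)/C=C(\C)CCC1(C)OCCO1 | intermediate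
7 | but-3-enoic acid | C=CCC(=O)O | starting material
8 | (2R,3E)-4-methyl-6-(2-methyl-1,3-dioxolan-2-yl)hex-3-en-2-yl but-3-enoate | C=CCC(=O)O[C@H](C)/C=C(\C)CCC1(C)OCCO1 | intermediate
9 | (1Z)-silyl ketene acetal of 8, not isolated: 1-(allylic alkoxy)-1-(trimethylsilyloxy)buta-1,3-diene, vinyl cis to OSi | C=C/C=C(\O[Si](C)(C)C)O[C@H](C)/C=C(\C)CCC1(C)OCCO1 | intermediate
10 | trimethylsilyl ester of acid 11, not isolated | C[Si](C)(C)OC(=O)[C@H](C=C)[C@@](C)(CCC1(C)OCCO1)/C=C/C | intermediate
11 | (2R,3S,4E)-2-ethenyl-3-methyl-3-[2-(2-methyl-1,3-dioxolan-2-yl)ethyl]hex-4-enoic acid | OC(=O)[C@H](C=C)[C@@](C)(CCC1(C)OCCO1)/C=C/C | intermediate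
12 | acyl imidazolide of acid 11, not isolated | O=C(n1ccnc1)[C@H](C=C)[C@@](C)(CCC1(C)OCCO1)/C=C/C | intermediate
13 | (2R,3S,4E)-2-ethenyl-N-methoxy-N,3-dimethyl-3-[2-(2-methyl-1,3-dioxolan-2-yl)ethyl]hex-4-enamide | CON(C)C(=O)[C@H](C=C)[C@@](C)(CCC1(C)OCCO1)/C=C/C | intermediate
14 | (4R,5S,6E)-4-ethenyl-5-methyl-5-[2-(2-methyl-1,3-dioxolan-2-yl)ethyl]octa-1,6-dien-3-one | C=CC(=O)[C@H](C=C)[C@@](C)(CCC1(C)OCCO1)/C=C/C | intermediate
15 | (4S,5R)-5-ethenyl-4-methyl-4-[2-(2-methyl-1,3-dioxolan-2-yl)ethyl]cyclopent-2-en-1-one (vinyl cis to the ring methyl) | CC1(CC[C@@]2(C)C=CC(=O)[C@@H]2C=C)OCCO1 | intermediate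
16 | (1S,4S,5R)-5-ethenyl-4-methyl-4-[2-(2-methyl-1,3-dioxolan-2-yl)ethyl]-1-(propan-2-yl)cyclopent-2-en-1-ol (OH, vinyl and ring methyl all cis) | CC1(CC[C@@]2(C)C=C[C@@](O)(C(C)C)[C@@H]2C=C)OCCO1 | intermediate
17 | triethyl{[(1S,4S,5R)-5-ethenyl-4-methyl-4-[2-(2-methyl-1,3-dioxolan-2-yl)ethyl]-1-(propan-2-yl)cyclopent-2-en-1-yl]oxy}silane | CC1(CC[C@@]2(C)C=C[C@@](O[Si](CC)(CC)CC)(C(C)C)[C@@H]2C=C)OCCO1 | intermediate
18 | 1-[(1R,2S,5S)-5-methyl-5-[2-(2-methyl-1,3-dioxolan-2-yl)ethyl]-2-(propan-2-yl)-2-(triethylsilyloxy)cyclopent-3-en-1-yl]ethan-1-one | CC1(CC[C@@]2(C)C=C[C@@](O[Si](CC)(CC)CC)(C(C)C)[C@@H]2C(C)=O)OCCO1 | intermediate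
19 | trimethylsilyl enol ether of 18 at the methyl carbon C7, not isolated | CC1(CC[C@@]2(C)C=C[C@@](O[Si](CC)(CC)CC)(C(C)C)[C@@H]2C(=C)O[Si](C)(C)C)OCCO1 | intermediate
20 | 2-bromo-1-[(1R,2S,5S)-5-methyl-5-[2-(2-methyl-1,3-dioxolan-2-yl)ethyl]-2-(propan-2-yl)-2-(triethylsilyloxy)cyclopent-3-en-1-yl]ethan-1-one | CC1(CC[C@@]2(C)C=C[C@@](O[Si](CC)(CC)CC)(C(C)C)[C@@H]2C(=O)CBr)OCCO1 | intermediate
21 | 2-bromo-1-[(1R,2S,5S)-5-methyl-5-(3-oxobutyl)-2-(propan-2-yl)-2-(triethylsilyloxy)cyclopent-3-en-1-yl]ethan-1-one | CC(=O)CC[C@@]1(C)C=C[C@@](O[Si](CC)(CC)CC)(C(C)C)[C@@H]1C(=O)CBr | intermediate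
22 | samarium(III) diiodide enolate of 21 at C7, not isolated | CC(=O)CC[C@@]1(C)C=C[C@@](O[Si](CC)(CC)CC)(C(C)C)[C@@H]1C(=C)O[Sm](I)I | intermediate
23 | (1S,4S,5R,8R)-8-hydroxy-4-(triethylsilyloxy)dauc-2-en-6-one (trans-fused; 8-OH cis to the C1 methyl) | O=C1C[C@](C)(O)CC[C@@]2(C)C=C[C@@](O[Si](CC)(CC)CC)(C(C)C)[C@H]12 | intermediate
24 | (1S,4S,5S,6S,8R)-4-(triethylsilyloxy)dauc-2-ene-6,8-diol (6-OH trans to 8-OH) | O[C@H]1C[C@](C)(O)CC[C@@]2(C)C=C[C@@](O[Si](CC)(CC)CC)(C(C)C)[C@H]12 | intermediate
25 | 4-hydroxy-3-methoxybenzoic acid (vanillic acid) | COc1cc(C(=O)O)ccc1O | starting material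
26 | tert-butyldimethylsilyl 4-(tert-butyldimethylsilyloxy)-3-methoxybenzoate, not isolated | COc1cc(C(=O)O[Si](C)(C)C(C)(C)C)ccc1O[Si](C)(C)C(C)(C)C | intermediate
27 | 4-(tert-butyldimethylsilyloxy)-3-methoxybenzoic acid | COc1cc(C(=O)O)ccc1O[Si](C)(C)C(C)(C)C | intermediate
28 | (1S,4S,5S,6S,8R)-8-hydroxy-4-(triethylsilyloxy)dauc-2-en-6-yl 4-(tert-butyldimethylsilyloxy)-3-methoxybenzoate | COc1cc(C(=O)O[C@H]2C[C@](C)(O)CC[C@@]3(C)C=C[C@@](O[Si](CC)(CC)CC)(C(C)C)[C@H]23)ccc1O[Si](C)(C)C(C)(C)C | intermediate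
29 | (1S,4S,5S,6S,8R)-4,8-dihydroxydauc-2-en-6-yl 4-hydroxy-3-methoxybenzoate (CNP0113302.1) | COc1cc(C(=O)O[C@H]2C[C@](C)(O)CC[C@@]3(C)C=C[C@@](O)(C(C)C)[C@H]23)ccc1O | target

**Step count**

Total steps: 18. Longest linear sequence: 17 (steps 1–15, 17 and 18; step 16 is a one-step branch).

**Steps most likely to fail, with fallbacks**

Step 14. The seven-membered ring may close more slowly than the samarium enolate is protonated or equilibrates, which would give the debrominated diketone or aldols from the C5 or C9 enolates; the C8 face could also be eroded if the chelate is not maintained. The fallback closes the ring by olefination and sets out from bromo ketone 21. Halide exchange (NaI, acetone) gives 2-iodo-1-[(1R,2S,5S)-5-methyl-5-(3-oxobutyl)-2-(propan-2-yl)-2-(triethylsilyloxy)cyclopent-3-en-1-yl]ethan-1-one F1. Arbuzov reaction with trimethyl phosphite converts it into the β-keto phosphonate F2. Intramolecular Horner–Wadsworth–Emmons reaction onto the C8 ketone (K2CO3, 18-crown-6, toluene, 60 °C, high dilution) gives the cycloheptenone (1S,4S,5R)-4-(triethylsilyloxy)dauca-2,7-dien-6-one F3. Nucleophilic epoxidation (t-BuOOH, DBU, CH2Cl2) gives the 7,8-epoxy ketone F4, and reductive cleavage of the C7–O bond (SmI2, THF–MeOH, −90 °C) returns to ketol 23. In this variant C8 is set by the face of the epoxidation, which is less secure than the chelated aldol, so separation of the C8 epimers may be needed.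

Step 5. Incomplete control of the dienolate geometry, competition of a boat transition state or isomerisation of the but-3-enoate to the crotonate would erode the C1/C5 diastereomer ratio. The fallback carries the vinyl group in masked, saturated form and sets out from alcohol 6. Esterification with 4-(phenylselanyl)butanoic acid (from γ-butyrolactone and sodium benzeneselenolate; DCC, DMAP) gives (2R,3E)-4-methyl-6-(2-methyl-1,3-dioxolan-2-yl)hex-3-en-2-yl 4-(phenylselanyl)butanoate F5. This is a simple alkyl ester, for which Z(O)-selective enolisation in THF–DMPU has direct precedent, and there is no acidic allylic α-hydrogen. Ireland–Claisen rearrangement under the conditions of step 5 gives the selenide acid F6, and oxidation to the selenoxide with syn-elimination (H2O2, pyridine, CH2Cl2, 0 °C → rt) unveils the vinyl group and returns to acid 11.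

Step 11. The vinyl group is flanked by a quaternary carbon and the silyloxy-bearing carbon, so the Wacker oxidation may be slow or may give the aldehyde by anti-Markovnikov attack. The fallback sets out from 17 and hydrates the alkene by oxymercuration–demercuration (Hg(OAc)2, THF–H2O; then NaBH4, NaOH), which is selective for the monosubstituted alkene, to give the secondary alcohol F7 as a mixture of carbinol epimers. Oxidation of F7 with Dess–Martin periodinane (NaHCO3, CH2Cl2) returns to methyl ketone 18.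

Further compounds
F1 | step 14 | 2-iodo-1-[(1R,2S,5S)-5-methyl-5-(3-oxobutyl)-2-(propan-2-yl)-2-(triethylsilyloxy)cyclopent-3-en-1-yl]ethan-1-one | CC(=O)CC[C@@]1(C)C=C[C@@](O[Si](CC)(CC)CC)(C(C)C)[C@@H]1C(=O)CI
F2 | step 14 | dimethyl {2-[(1R,2S,5S)-5-methyl-5-(3-oxobutyl)-2-(propan-2-yl)-2-(triethylsilyloxy)cyclopent-3-en-1-yl]-2-oxoethyl}phosphonate | CC(=O)CC[C@@]1(C)C=C[C@@](O[Si](CC)(CC)CC)(C(C)C)[C@@H]1C(=O)CP(=O)(OC)OC
F3 | step 14 | (1S,4S,5R)-4-(triethylsilyloxy)dauca-2,7-dien-6-one | O=C1C=C(C)CC[C@@]2(C)C=C[C@@](O[Si](CC)(CC)CC)(C(C)C)[C@H]12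
F4 | step 14 | (1S,4S,5R,7R,8R)-7,8-epoxy-4-(triethylsilyloxy)dauc-2-en-6-one (epoxide oxygen cis to the C1 methyl) | O=C1[C@@H]2O[C@]2(C)CC[C@@]3(C)C=C[C@@](O[Si](CC)(CC)CC)(C(C)C)[C@H]13
F5 | step 5 | (2R,3E)-4-methyl-6-(2-methyl-1,3-dioxolan-2-yl)hex-3-en-2-yl 4-(phenylselanyl)butanoate | O=C(CCC[Se]c1ccccc1)O[C@H](C)/C=C(\C)CCC1(C)OCCO1
F6 | step 5 | (2R,3S,4E)-3-methyl-3-[2-(2-methyl-1,3-dioxolan-2-yl)ethyl]-2-[2-(phenylselanyl)ethyl]hex-4-enoic acid | OC(=O)[C@H](CC[Se]c1ccccc1)[C@@](C)(CCC1(C)OCCO1)/C=C/C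
F7 | step 11 | 1-[(1S,2S,5S)-5-methyl-5-[2-(2-methyl-1,3-dioxolan-2-yl)ethyl]-2-(propan-2-yl)-2-(triethylsilyloxy)cyclopent-3-en-1-yl]ethan-1-ol (carbinol epimers) | CC1(CC[C@@]2(C)C=C[C@@](O[Si](CC)(CC)CC)(C(C)C)[C@@H]2C(C)O)OCCO1
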